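**Retrosynthetic overview**
1. The furan ring is closed last. An o-hydroxyaryl β-keto ester undergoes acid-catalysed cyclodehydration (O–C2 bond) once two benzyl ethers have been removed together.
2. The key C2–CH2 bond comes from a decarboxylative crossed Claisen condensation of a 2-arylpropanoyl imidazolide with magnesium methyl malonate.
3. The 2-arylpropanoic acid comes from oxidative cleavage of an o-(1-methylallyl)phenol. That phenol is made by aromatic Claisen rearrangement of a crotyl ether, which sets C3a–C3 and the C3 methyl at the only free ortho site.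
4. The biaryl comes from Suzuki coupling of 3-bromo-2,5-dimethoxyphenol with 4-(benzyloxy)phenylboronic acid. The bromophenol is made from 4-methoxyphenol by dibromination, methylation and mono Br/Li exchange–borylation–oxidation.
5. Ring order: both benzene rings are purchased, and the furan is the only ring formed, in the final step.

Assumption: the target SMILES has no stereocentre, no stereogenic double bond and no hindered biaryl axis. The target is therefore achiral and needs no stereocontrol. The stereocentres in 11–22 are carried racemic or as diastereomer mixtures and disappear on aromatisation.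

**Step 1**
Reactants: 1 4-methoxyphenol
Product: 2 2,6-dibromo-4-methoxyphenol
Conditions: Br2 (2.1 equiv), CH2Cl2, 0 °C to rt
Reagents that add atoms: bromine BrBr
Why: Electrophilic aromatic bromination in which the free hydroxyl outweighs the methoxy group as director, so with the para position blocked both bromines enter ortho to OH and give the symmetrical dibromide.

**Step 2**
Reactants: 2 2,6-dibromo-4-methoxyphenol
Product: 3 1,3-dibromo-2,5-dimethoxybenzene
Conditions: MeI (1.5 equiv), K2CO3 (2 equiv), acetone, reflux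
Reagents that add atoms: iodomethane CI
Why: Williamson ether synthesis (SN2 on MeI) of an acidic 2,6-dibromophenoxide, which is clean despite the flanking bromines.

**Step 3**
Reactants: 3 1,3-dibromo-2,5-dimethoxybenzene
Product: 6 3-bromo-2,5-dimethoxyphenol, via aryllithium 4 (not isolated), via dimethyl arylboronate 5 (not isolated)
Conditions: n-BuLi (1.0 equiv), THF, −78 °C; B(OMe)3 (1.5 equiv), −78 °C to rt; AcOH, 30% aq H2O2, 0 °C to rt
Reagents that add atoms: n-butyllithium [Li]CCCC (lithium of 4); trimethyl borate COB(OC)OC (boron unit of 5); hydrogen peroxide OO (phenol oxygen of 6)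
Why: Bromine–lithium exchange with one equivalent of n-BuLi on a symmetrical dibromide gives a single methoxy-chelated aryllithium (the remaining Br is meta, so no aryne), and borylation followed by peroxide-induced 1,2-aryl migration (boronate oxidation) delivers the phenol.

**Step 4**
Reactants: 6 3-bromo-2,5-dimethoxyphenol; 7 4-(benzyloxy)phenylboronic acid
Product: 8 4'-(benzyloxy)-2,5-dimethoxybiphenyl-3-ol
Conditions: Pd(dppf)Cl2 (3 mol %), K2CO3 (3 equiv), degassed 1,4-dioxane/H2O (4:1), 90 °C; acidify to pH 5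
Reagents that add atoms: none
Why: Suzuki–Miyaura coupling of an aryl bromide carrying only one ortho substituent, a reaction that tolerates a free phenol when extra base is present and air is excluded.

**Step 5**
Reactants: 8 4'-(benzyloxy)-2,5-dimethoxybiphenyl-3-ol; 9 (E)-crotyl bromide (E-rich technical grade)
Product: 10 4'-(benzyloxy)-3-[(E)-but-2-en-1-yloxy]-2,5-dimethoxybiphenyl
Conditions: K2CO3 (2 equiv), DMF, rt to 50 °C
Reagents that add atoms: none
Why: Williamson O-allylation (SN2 at the primary allylic carbon), where the E/Z ratio of the ether does not matter because both isomers give the same rearrangement product.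

**Step 6**
Reactants: 10 4'-(benzyloxy)-3-[(E)-but-2-en-1-yloxy]-2,5-dimethoxybiphenyl
Product: 12 rac-4'-(benzyloxy)-4-(but-3-en-2-yl)-2,5-dimethoxybiphenyl-3-ol, via ortho-dienone 11 (not isolated)
Conditions: PhNEt2, 200 °C, Ar, 6 h
Reagents that add atoms: none
Why: The aromatic Claisen rearrangement ([3,3]-sigmatropic shift, then tautomerisation) can end only at the single unsubstituted ortho carbon, forging the future C3a–C3 bond with allyl inversion so that the methyl branch sits on the benzylic carbon, whose configuration is racemic and is erased in step 12.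

**Step 7**
Reactants: 12 rac-4'-(benzyloxy)-4-(but-3-en-2-yl)-2,5-dimethoxybiphenyl-3-ol
Product: 13 rac-3,4'-bis(benzyloxy)-4-(but-3-en-2-yl)-2,5-dimethoxybiphenyl
Conditions: BnBr (1.3 equiv), K2CO3 (2 equiv), n-Bu4NI (5 mol %), DMF, 60 °C
Reagents that add atoms: benzyl bromide BrCc1ccccc1
Why: Williamson benzylation masks the phenol so that the coming aldehyde and acid cannot close to a lactol or lactone, and it uses the same group as the distal phenol so that both are removed together.

**Step 8**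
Reactants: 13 rac-3,4'-bis(benzyloxy)-4-(but-3-en-2-yl)-2,5-dimethoxybiphenyl
Product: 15 rac-2-[3,4'-bis(benzyloxy)-2,5-dimethoxybiphenyl-4-yl]propanal, via vicinal diol 14 (not isolated)
Conditions: OsO4 (2 mol %), NaIO4 (4 equiv), 2,6-lutidine (2 equiv), 1,4-dioxane/H2O (3:1), rt
Reagents that add atoms: osmium tetroxide O=[Os](=O)(=O)=O (catalytic oxygen carrier); sodium periodate [Na+].[O-]I(=O)(=O)=O (terminal oxygen source)
Why: In the Lemieux–Johnson oxidation OsO4 dihydroxylates the only alkene, a monosubstituted vinyl group, and NaIO4 cleaves the diol in situ, with 2,6-lutidine suppressing over-oxidation of the enolisable aldehyde.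

**Step 9**
Reactants: 15 rac-2-[3,4'-bis(benzyloxy)-2,5-dimethoxybiphenyl-4-yl]propanal
Product: 16 rac-2-[3,4'-bis(benzyloxy)-2,5-dimethoxybiphenyl-4-yl]propanoic acid
Conditions: NaClO2 (2 equiv), NaH2PO4 (3 equiv), 2-methyl-2-butene (15 equiv), t-BuOH/H2O (4:1), rt
Reagents that add atoms: sodium chlorite [Na+].[O-]Cl=O
Why: The Pinnick oxidation is selective for aldehydes, and the large excess of 2-methyl-2-butene traps HOCl before it can chlorinate the electron-rich rings.

**Step 10 (key step)**
Reactants: 16 rac-2-[3,4'-bis(benzyloxy)-2,5-dimethoxybiphenyl-4-yl]propanoic acid; 17 potassium monomethyl malonate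
Product: 20 rac-methyl 4-[3,4'-bis(benzyloxy)-2,5-dimethoxybiphenyl-4-yl]-3-oxopentanoate, via acyl imidazolide 18 (not isolated), via acylmalonic half-ester 19 (not isolated)
Conditions: CDI (1.2 equiv), THF, rt, 2 h; then 17 (2 equiv)/MgCl2 (2.5 equiv)/Et3N (3 equiv) pre-stirred in MeCN, rt to 45 °C; 1 M HCl work-up
Reagents that add atoms: 1,1'-carbonyldiimidazole O=C(n1ccnc1)n1ccnc1 (imidazolyl group of 18 only)
Why: In the Masamune–Brooks decarboxylative crossed Claisen condensation the chelated magnesium malonate half-ester enolate is barely basic, so it C-acylates the acyl imidazolide instead of deprotonating its acidic α-aryl C–H, and loss of CO2 makes formation of the C2–CH2 bond irreversible.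

**Step 11**
Reactants: 20 rac-methyl 4-[3,4'-bis(benzyloxy)-2,5-dimethoxybiphenyl-4-yl]-3-oxopentanoate
Product: 21 rac-methyl 4-(3,4'-dihydroxy-2,5-dimethoxybiphenyl-4-yl)-3-oxopentanoate
Conditions: H2 (1 atm), 10% Pd/C, EtOAc/MeOH (1:1), rt
Reagents that add atoms: none
Why: Catalytic hydrogenolysis cleaves both aryl benzyl ethers under neutral conditions that leave the β-keto ester, the methyl ethers and the arenes untouched.

**Step 12**
Reactants: 21 rac-methyl 4-(3,4'-dihydroxy-2,5-dimethoxybiphenyl-4-yl)-3-oxopentanoate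
Product: 23 phenylcandilide B, via cyclic hemiketal 22 (not isolated)
Conditions: p-TsOH·H2O (10 mol %), 1,2-dichloroethane, 70 °C
Reagents that add atoms: none
Why: Acid-catalysed cyclodehydration of an o-hydroxybenzyl ketone (five-membered hemiketalisation, then loss of water) is driven by benzofuran aromaticity, removes the last stereocentres and faces no real competition from seven-membered lactonisation onto the ester.

**Compound list**
1 | 4-methoxyphenol | COc1ccc(O)cc1 | starting material
2 | 2,6-dibromo-4-methoxyphenol | COc1cc(Br)c(O)c(Br)c1 | intermediate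
3 | 1,3-dibromo-2,5-dimethoxybenzene | COc1cc(Br)c(OC)c(Br)c1 | intermediate
4 | (3-bromo-2,5-dimethoxyphenyl)lithium (formed in situ) | [Li]c1cc(OC)cc(Br)c1OC | intermediate
5 | dimethyl (3-bromo-2,5-dimethoxyphenyl)boronate (formed in situ) | COB(OC)c1cc(OC)cc(Br)c1OC | intermediate
6 | 3-bromo-2,5-dimethoxyphenol | COc1cc(O)c(OC)c(Br)c1 | intermediate
7 | 4-(benzyloxy)phenylboronic acid | OB(O)c1ccc(OCc2ccccc2)cc1 | starting material
8 | 4'-(benzyloxy)-2,5-dimethoxybiphenyl-3-ol | COc1cc(O)c(OC)c(-c2ccc(OCc3ccccc3)cc2)c1 | intermediate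
9 | (E)-crotyl bromide, (E)-1-bromobut-2-ene | C/C=C/CBr | starting material
10 | 4'-(benzyloxy)-3-[(E)-but-2-en-1-yloxy]-2,5-dimethoxybiphenyl | C/C=C/COc1cc(OC)cc(-c2ccc(OCc3ccccc3)cc2)c1OC | intermediate
11 | 3-[4-(benzyloxy)phenyl]-6-(but-3-en-2-yl)-2,5-dimethoxycyclohexa-2,4-dien-1-one (formed in situ, diastereomer mixture) | O=C1C(OC)=C(c2ccc(OCc3ccccc3)cc2)C=C(OC)C1C(C)C=C | intermediate
12 | rac-4'-(benzyloxy)-4-(but-3-en-2-yl)-2,5-dimethoxybiphenyl-3-ol | C=CC(C)c1c(O)c(OC)c(-c2ccc(OCc3ccccc3)cc2)cc1OC | intermediate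
13 | rac-3,4'-bis(benzyloxy)-4-(but-3-en-2-yl)-2,5-dimethoxybiphenyl | C=CC(C)c1c(OCc2ccccc2)c(OC)c(-c2ccc(OCc3ccccc3)cc2)cc1OC | intermediate
14 | 3-[3,4'-bis(benzyloxy)-2,5-dimethoxybiphenyl-4-yl]butane-1,2-diol (formed in situ, diastereomer mixture) | OCC(O)C(C)c1c(OCc2ccccc2)c(OC)c(-c2ccc(OCc3ccccc3)cc2)cc1OC | intermediate
15 | rac-2-[3,4'-bis(benzyloxy)-2,5-dimethoxybiphenyl-4-yl]propanal | O=CC(C)c1c(OCc2ccccc2)c(OC)c(-c2ccc(OCc3ccccc3)cc2)cc1OC | intermediate
16 | rac-2-[3,4'-bis(benzyloxy)-2,5-dimethoxybiphenyl-4-yl]propanoic acid | OC(=O)C(C)c1c(OCc2ccccc2)c(OC)c(-c2ccc(OCc3ccccc3)cc2)cc1OC | intermediate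
17 | potassium monomethyl malonate | [K+].[O-]C(=O)CC(=O)OC | starting material
18 | rac-1-{2-[3,4'-bis(benzyloxy)-2,5-dimethoxybiphenyl-4-yl]propanoyl}imidazole (formed in situ) | O=C(n1ccnc1)C(C)c2c(OCc3ccccc3)c(OC)c(-c3ccc(OCc4ccccc4)cc3)cc2OC | intermediate
19 | 4-[3,4'-bis(benzyloxy)-2,5-dimethoxybiphenyl-4-yl]-2-(methoxycarbonyl)-3-oxopentanoic acid (formed in situ as its magnesium chelate, diastereomer mixture) | COC(=O)C(C(=O)O)C(=O)C(C)c1c(OCc2ccccc2)c(OC)c(-c2ccc(OCc3ccccc3)cc2)cc1OC | intermediate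
20 | rac-methyl 4-[3,4'-bis(benzyloxy)-2,5-dimethoxybiphenyl-4-yl]-3-oxopentanoate | COC(=O)CC(=O)C(C)c1c(OCc2ccccc2)c(OC)c(-c2ccc(OCc3ccccc3)cc2)cc1OC | intermediate
21 | rac-methyl 4-(3,4'-dihydroxy-2,5-dimethoxybiphenyl-4-yl)-3-oxopentanoate | COC(=O)CC(=O)C(C)c1c(O)c(OC)c(-c2ccc(O)cc2)cc1OC | intermediate
22 | methyl 2-[2-hydroxy-6-(4-hydroxyphenyl)-4,7-dimethoxy-3-methyl-2,3-dihydrobenzofuran-2-yl]acetate (formed in situ, diastereomer mixture) | COC(=O)CC1(O)Oc2c(OC)c(-c3ccc(O)cc3)cc(OC)c2C1C | intermediate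
23 | phenylcandilide B, methyl 2-[6-(4-hydroxyphenyl)-4,7-dimethoxy-3-methylbenzofuran-2-yl]acetate (achiral) | COC(=O)Cc1oc2c(OC)c(-c3ccc(O)cc3)cc(OC)c2c1C | target

**Total step count:** 12. **Longest linear sequence:** 12 steps (1 to 23).

**Steps most likely to fail, with fallbacks**

**Step 4 (Suzuki coupling on a free, electron-rich bromophenol).** The risks are catalyst inhibition and oxidation of the phenoxide.
- The fallback sets out from 6 and comes back at 13. It postpones the biaryl coupling until the phenol is masked and no aryl allyl ether remains that zerovalent palladium could ionise.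
- Compound 6 is alkylated with 9 (K2CO3, DMF) to 1-bromo-3-[(E)-but-2-en-1-yloxy]-2,5-dimethoxybenzene F1.
- F1 is heated (PhNEt2, 200 °C) and passes through 3-bromo-6-(but-3-en-2-yl)-2,5-dimethoxycyclohexa-2,4-dien-1-one F2 to rac-3-bromo-6-(but-3-en-2-yl)-2,5-dimethoxyphenol F3.
- Benzylation (BnBr, K2CO3, DMF, 60 °C) gives rac-2-(benzyloxy)-4-bromo-1-(but-3-en-2-yl)-3,6-dimethoxybenzene F4.
- F4 is then coupled with 7 (Pd(dppf)Cl2, K3PO4, dioxane/H2O, 85 °C) to give 13 directly.

**Step 6 (thermal Claisen rearrangement into a crowded ortho site).** The risks are para migration, ether cleavage and cyclisation at 200 °C.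
- The fallback sets out from 8 and comes back at 15. It builds the branched side chain by carbonyl chemistry instead of a sigmatropic shift.
- Ortho-specific formylation of 8 (MgCl2, Et3N, paraformaldehyde, MeCN, reflux) gives 4'-(benzyloxy)-3-hydroxy-2,5-dimethoxybiphenyl-4-carbaldehyde F5.
- Benzylation (BnBr, K2CO3, DMF) gives 3,4'-bis(benzyloxy)-2,5-dimethoxybiphenyl-4-carbaldehyde F6.
- MeMgBr (THF, 0 °C) gives rac-1-[3,4'-bis(benzyloxy)-2,5-dimethoxybiphenyl-4-yl]ethanol F7.
- Dess–Martin oxidation gives 1-[3,4'-bis(benzyloxy)-2,5-dimethoxybiphenyl-4-yl]ethanone F8.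
- Corey–Chaykovsky methylenation (Me3SI, NaH, DMSO/THF) gives rac-2-[3,4'-bis(benzyloxy)-2,5-dimethoxybiphenyl-4-yl]-2-methyloxirane F9.
- Meinwald rearrangement (catalytic BF3·OEt2, CH2Cl2, −78 °C) proceeds through the tertiary benzylic cation and a 1,2-hydride shift to deliver aldehyde 15.

**Step 10 (acylation by a hindered, α-branched, 2,6-dioxygenated arylpropanoyl imidazolide).** The risks are slow C-acylation and return of acid 16.
- The fallback sets out from 15, so it also skips step 9, and comes back at 20. It uses the far less hindered aldehyde as the electrophile in an intermolecular aldol addition.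
- The lithium enolate of methyl acetate (LDA, MeOAc, THF, −78 °C) adds to 15 to give methyl 4-[3,4'-bis(benzyloxy)-2,5-dimethoxybiphenyl-4-yl]-3-hydroxypentanoate F10 as a diastereomer mixture of no consequence.
- Dess–Martin periodinane (NaHCO3, CH2Cl2, rt) oxidises F10 to β-keto ester 20.

**Further compounds**
F1 | step 4 | 1-bromo-3-[(E)-but-2-en-1-yloxy]-2,5-dimethoxybenzene | C/C=C/COc1cc(OC)cc(Br)c1OC
F2 | step 4 | 3-bromo-6-(but-3-en-2-yl)-2,5-dimethoxycyclohexa-2,4-dien-1-one | O=C1C(OC)=C(Br)C=C(OC)C1C(C)C=C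
F3 | step 4 | rac-3-bromo-6-(but-3-en-2-yl)-2,5-dimethoxyphenol | C=CC(C)c1c(O)c(OC)c(Br)cc1OC
F4 | step 4 | rac-2-(benzyloxy)-4-bromo-1-(but-3-en-2-yl)-3,6-dimethoxybenzene | C=CC(C)c1c(OCc2ccccc2)c(OC)c(Br)cc1OC
F5 | step 6 | 4'-(benzyloxy)-3-hydroxy-2,5-dimethoxybiphenyl-4-carbaldehyde | O=Cc1c(O)c(OC)c(-c2ccc(OCc3ccccc3)cc2)cc1OC
F6 | step 6 | 3,4'-bis(benzyloxy)-2,5-dimethoxybiphenyl-4-carbaldehyde | O=Cc1c(OCc2ccccc2)c(OC)c(-c2ccc(OCc3ccccc3)cc2)cc1OC
F7 | step 6 | rac-1-[3,4'-bis(benzyloxy)-2,5-dimethoxybiphenyl-4-yl]ethanol | CC(O)c1c(OCc2ccccc2)c(OC)c(-c2ccc(OCc3ccccc3)cc2)cc1OC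
F8 | step 6 | 1-[3,4'-bis(benzyloxy)-2,5-dimethoxybiphenyl-4-yl]ethanone | CC(=O)c1c(OCc2ccccc2)c(OC)c(-c2ccc(OCc3ccccc3)cc2)cc1OC
F9 | step 6 | rac-2-[3,4'-bis(benzyloxy)-2,5-dimethoxybiphenyl-4-yl]-2-methyloxirane | CC1(CO1)c2c(OCc3ccccc3)c(OC)c(-c3ccc(OCc4ccccc4)cc3)cc2OC
F10 | step 10 | methyl 4-[3,4'-bis(benzyloxy)-2,5-dimethoxybiphenyl-4-yl]-3-hydroxypentanoate (diastereomer mixture) | COC(=O)CC(O)C(C)c1c(OCc2ccccc2)c(OC)c(-c2ccc(OCc3ccccc3)cc2)cc1OC
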